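- Dissolved substrate has a forward half-life of 0.16 s against the coupling partner as charged, much shorter than the 16.9 s that dissolving needs to refill the solution, so I expect a thin solution and treat dissolving as the rate-limiting step.

solid substrate 32 mM; coupling partner 64.0 mM; time 20 s

* target and crystals together at 20 s, in percent of the solid substrate charged
* concentration of dissolved substrate in solution at 20 s, in percent of saturation

- target is meant together with its crystals
- solid, in amounts per volume of the solution: solid substrate, crystals
- at the start none of the solid substrate is in solution
- dissolved substrate means what is dissolved; the solid is not counted in it
- run time (flask): 20 s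

    solid substrate ⇌ dissolved substrate, rate k1*(cs1 - [dissolved substrate]) while solid is left; crystals form when [dissolved substrate] > cs1 (cs1 = 16 mM, k1 = 0.059 s⁻¹)
    crystals ⇌ target, rate k2*(cs2 - [target]) while solid is left; crystals form when [target] > cs2 (cs2 = 26 mM, k2 = 0.67 s⁻¹)
    dissolved substrate + coupling partner ⇌ target (K3 = 120 M⁻¹, k3 = 67 M⁻¹ s⁻¹)
    target ⇌ isomer of the product (K4 = 1.1, k4 = 0.10 s⁻¹)

- For my top bound I use the delivery ceiling, the solubility times the dissolution coefficient times the time, as a share of the charge: 59.0%, which is what the solid delivers into a solution kept empty.
- That ceiling is 18.9 mM, less than the 26 mM target needs for crystals, so I count no crystals.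
- For my bottom bound I am pessimistic on each count. I take the coupling partner as down by the full ceiling, which puts one part of dissolved substrate against 5.41 of target. I hold the solution from the start at the level this gives for the full ceiling, 3.49 mM, which slows delivery to 46.1%. I also let the isomer of the product take its full 1.1 per target. This leaves 20.2%.
- I bring the top down by counting the lag of the isomer behind a steady feed. Its relaxation half-life of 3.63 s is short against 20 s, but it gives a lag of 5.24 s, and I count feed younger than that as still target. My top becomes 36.2%.
- The forecast gives 30% and 12%, on the ground that “Dissolved substrate therefore sits at quasi-steady state”, and its yield lies inside my bracket.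
- The flask gives 29.9% and 11.8%, and the yield lies inside the bracket too.

- While solid stood in this flask, dissolving ran nearly evenly, with 51% of its turnover done at 10.0 s. By 20 s it had delivered 55.1% against the ceiling of 59.0%, leaving 44.9% as solid. Coupling ran alongside it, at 20% of its turnover by 4.00 s, while the isomer trailed, reaching the midpoint of its turnover at 12.1 s and standing at 19.3% against 29.9% of target. In the same flask read at 80 s, the ceiling is 236%, more than the whole charge, and solid substrate stands at 0%, with target at 42.8%.

(The rate constants were chosen freely.)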